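The A ring is a 1,2,3,5-tetraoxygenated benzene whose ring oxygen O1 (on C8a) and O7 flank the C8 methoxy group and are symmetry-equivalent in phenol 4, while O5 is the odd one. The route rests on disconnecting O1–C2 and the C3–heteroatom bond together: an iodonium-triggered 6-endo-dig cyclization of ynone 10, in which the benzyl ether oxygen next to the methoxy group closes the pyranone with loss of benzyl chloride while O5 stays masked as a pivalate. One operation forms the C ring, fixes the 8-methoxy (not 6-methoxy) pattern and installs C3–I as the handle for the 3-hydroxyl. Ynone 10 comes from aryl iodide 6, CO and alkyne 9.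

Key step: step 8

Remark: the target has no stereocentre and no other stereogenic element, so it is prepared as the achiral compound shown; aldehydes 1 and 7 are taken as catalogue compounds.

Step 1
Reactants: 1 3,5-dihydroxy-4-methoxybenzaldehyde
Product: 2 3,5-bis(benzyloxy)-4-methoxybenzaldehyde
Conditions: BnBr (2.4 equiv), K2CO3, DMF, 60 °C
Reagents that add atoms: benzyl bromide, BrCc1ccccc1
Why: Williamson etherification of both phenols should proceed cleanly, the non-enolisable aldehyde being inert to K2CO3/BnBr.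

Step 2
Reactants: 2 3,5-bis(benzyloxy)-4-methoxybenzaldehyde
Product: 4 3,5-bis(benzyloxy)-4-methoxyphenol, via aryl formate 3 (not isolated)
Conditions: mCPBA, CH2Cl2, rt; aq. NaHCO3 wash; then K2CO3 (cat.), MeOH, rt
Reagents that add atoms: 3-chloroperbenzoic acid, OOC(=O)c1cccc(Cl)c1
Why: Baeyer–Villiger (Dakin-type) oxidation, in which the electron-rich aryl group migrates in the Criegee intermediate to give formate 3, and mild methanolysis should then free the mirror-symmetric phenol 4.

Step 3
Reactants: 4 3,5-bis(benzyloxy)-4-methoxyphenol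
Product: 5 3,5-bis(benzyloxy)-4-methoxyphenyl 2,2-dimethylpropanoate
Conditions: PivCl, Et3N, DMAP (cat.), CH2Cl2, 0 °C to rt
Reagents that add atoms: pivaloyl chloride, CC(C)(C)C(Cl)=O
Why: DMAP-catalysed acylation of the phenol should mask the future O5 as a non-nucleophilic ester that tolerates Pd(0), ICl and a cold Grignard reagent.

Step 4
Reactants: 5 3,5-bis(benzyloxy)-4-methoxyphenyl 2,2-dimethylpropanoate
Product: 6 3,5-bis(benzyloxy)-2-iodo-4-methoxyphenyl 2,2-dimethylpropanoate
Conditions: NIS (1.05 equiv), TFA (10 mol %), MeCN, 0 °C to rt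
Reagents that add atoms: N-iodosuccinimide, O=C1CCC(=O)N1I
Why: Electrophilic aromatic iodination should occur at one of the two equivalent ring positions (ortho and para to the benzyloxy groups), so either site gives the same iodide, and one equivalent of NIS limits diiodination.

Step 5
Reactants: 7 3-hydroxy-4,5-dimethoxybenzaldehyde
Product: 8 3-(benzyloxy)-4,5-dimethoxybenzaldehyde
Conditions: BnBr, K2CO3, DMF, 60 °C
Reagents that add atoms: benzyl bromide, BrCc1ccccc1
Why: Williamson etherification of the single phenol.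

Step 6
Reactants: 8 3-(benzyloxy)-4,5-dimethoxybenzaldehyde
Product: 9 1-(benzyloxy)-5-ethynyl-2,3-dimethoxybenzene
Conditions: dimethyl (1-diazo-2-oxopropyl)phosphonate, K2CO3, MeOH, rt
Reagents that add atoms: dimethyl (1-diazo-2-oxopropyl)phosphonate, COP(=O)(OC)C(=[N+]=[N-])C(C)=O
Why: Seyferth–Gilbert homologation with the Ohira–Bestmann reagent, in which the diazomethylphosphonate anion formed in situ adds to the non-enolisable aldehyde and the alkylidene carbene left after loss of phosphate and N2 rearranges to the terminal alkyne.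

Step 7
Reactants: 6 3,5-bis(benzyloxy)-2-iodo-4-methoxyphenyl 2,2-dimethylpropanoate; 9 1-(benzyloxy)-5-ethynyl-2,3-dimethoxybenzene
Product: 10 3,5-bis(benzyloxy)-2-{3-[3-(benzyloxy)-4,5-dimethoxyphenyl]prop-2-ynoyl}-4-methoxyphenyl 2,2-dimethylpropanoate
Conditions: CO (1 atm), PdCl2(PPh3)2 (5 mol %), CuI (2 mol %), Et3N, THF, 45 °C
Reagents that add atoms: carbon monoxide, [C-]#[O+]
Why: Three-component carbonylative Sonogashira coupling (oxidative addition to Ar–I, CO insertion, which is favoured for a hindered electron-rich aryl–Pd, transmetalation with the copper acetylide, reductive elimination), with the pivalate preventing the neighbouring oxygen from closing onto the new ynone.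

Step 8
Reactants: 10 3,5-bis(benzyloxy)-2-{3-[3-(benzyloxy)-4,5-dimethoxyphenyl]prop-2-ynoyl}-4-methoxyphenyl 2,2-dimethylpropanoate
Product: 12 7-(benzyloxy)-2-[3-(benzyloxy)-4,5-dimethoxyphenyl]-3-iodo-8-methoxy-4-oxo-4H-chromen-5-yl 2,2-dimethylpropanoate, via O-benzyl chromenylium chloride 11 (not isolated)
Conditions: ICl (1.2 equiv), CH2Cl2, −78 °C; aq. Na2S2O3
Reagents that add atoms: iodine monochloride, ClI
Why: ICl transfers I+ to the ynone triple bond and the positive charge develops at C2, which is both the conjugate position of the ynone and benzylic to the trioxygenated B ring; the ortho benzyl ether oxygen attacks C2 anti to iodine to give O-benzyl chromenylium ion 11, which chloride dealkylates by SN2 attack at the benzylic CH2, so that O1–C2 and C3–I form in one operation. The closest known reaction type is the ICl-induced dealkylative iodocyclization of o-alkoxyaryl alkynones to 3-iodochromones. The pyran-4-one ring closes in the 6-endo-dig mode, preferred over 5-exo-dig (aurone) because only C2 stabilises the cation. No stereocentre is formed. The step needs chemoselectivity between the two oxygens ortho to the ketone, and this is secured because O5 is acylated (its lone pair is delocalised into the pivaloyl carbonyl) while the ether oxygen, which by the symmetry of 4 is necessarily the one next to the methoxy group, is the only nucleophile in reach, so the 8-methoxy isomer must result. Iodination of the electron-rich arenes should be held back at −78 °C with only a slight excess of ICl, the activated alkyne being the fastest partner.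

Step 9
Reactants: 12 7-(benzyloxy)-2-[3-(benzyloxy)-4,5-dimethoxyphenyl]-3-iodo-8-methoxy-4-oxo-4H-chromen-5-yl 2,2-dimethylpropanoate
Product: 15 7-(benzyloxy)-2-[3-(benzyloxy)-4,5-dimethoxyphenyl]-3-hydroxy-8-methoxy-4-oxo-4H-chromen-5-yl 2,2-dimethylpropanoate, via C3 magnesium reagent 13 (not isolated), via C3 dimethyl boronate 14 (not isolated)
Conditions: iPrMgCl·LiCl (1.1 equiv), THF, −78 °C, 15 min; B(OMe)3, −78 to 0 °C; AcOH, 30% H2O2, 0 °C to rt
Reagents that add atoms: hydrogen peroxide, OO; for intermediates 13 and 14 only: isopropylmagnesium chloride, CC(C)[Mg]Cl; trimethyl borate, COB(OC)OC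
Why: Iodine–magnesium exchange at the α-iodo enone should be fast at −78 °C (the hindered pivalate is tolerated), and borylation followed by peroxide oxidation of the C–B bond (1,2-shift from boron to oxygen) is the sequence used for C3-metalated flavones to give the 3-hydroxyl.

Step 10
Reactants: 15 7-(benzyloxy)-2-[3-(benzyloxy)-4,5-dimethoxyphenyl]-3-hydroxy-8-methoxy-4-oxo-4H-chromen-5-yl 2,2-dimethylpropanoate
Product: 17 3,5,7-trihydroxy-2-(3-hydroxy-4,5-dimethoxyphenyl)-8-methoxy-4H-chromen-4-one, via depivaloylated dibenzyl ether 16 (not isolated)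
Conditions: K2CO3, MeOH/THF, 40 °C (argon); then AcOH, Pd/C (10 %), H2 (1 atm), rt
Reagents that add atoms: none
Why: Methanolysis of the peri-activated aryl pivalate followed by hydrogenolysis of the two benzyl ethers over Pd/C should free all four hydroxyls, the methyl ethers and the flavonol core being inert.

Compound list
1 | 3,5-dihydroxy-4-methoxybenzaldehyde | COc1c(O)cc(C=O)cc1O | starting material
2 | 3,5-bis(benzyloxy)-4-methoxybenzaldehyde | COc1c(OCc2ccccc2)cc(C=O)cc1OCc1ccccc1 | intermediate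
3 | 3,5-bis(benzyloxy)-4-methoxyphenyl formate | COc1c(OCc2ccccc2)cc(OC=O)cc1OCc1ccccc1 | intermediate (not isolated)
4 | 3,5-bis(benzyloxy)-4-methoxyphenol | COc1c(OCc2ccccc2)cc(O)cc1OCc1ccccc1 | intermediate
5 | 3,5-bis(benzyloxy)-4-methoxyphenyl 2,2-dimethylpropanoate | COc1c(OCc2ccccc2)cc(OC(=O)C(C)(C)C)cc1OCc1ccccc1 | intermediate
6 | 3,5-bis(benzyloxy)-2-iodo-4-methoxyphenyl 2,2-dimethylpropanoate | COc1c(OCc2ccccc2)cc(OC(=O)C(C)(C)C)c(I)c1OCc1ccccc1 | intermediate
7 | 3-hydroxy-4,5-dimethoxybenzaldehyde | COc1cc(C=O)cc(O)c1OC | starting material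
8 | 3-(benzyloxy)-4,5-dimethoxybenzaldehyde | COc1cc(C=O)cc(OCc2ccccc2)c1OC | intermediate
9 | 1-(benzyloxy)-5-ethynyl-2,3-dimethoxybenzene | COc1cc(C#C)cc(OCc2ccccc2)c1OC | intermediate
10 | 3,5-bis(benzyloxy)-2-{3-[3-(benzyloxy)-4,5-dimethoxyphenyl]prop-2-ynoyl}-4-methoxyphenyl 2,2-dimethylpropanoate | COc1c(OCc2ccccc2)cc(OC(=O)C(C)(C)C)c(C(=O)C#Cc2cc(OC)c(OC)c(OCc3ccccc3)c2)c1OCc1ccccc1 | intermediate
11 | 1,7-dibenzyl-type oxonium: 1-benzyl-7-(benzyloxy)-2-[3-(benzyloxy)-4,5-dimethoxyphenyl]-3-iodo-8-methoxy-4-oxo-5-(pivaloyloxy)-4H-chromen-1-ium chloride | COc1cc(C2=C(I)C(=O)c3c(OC(=O)C(C)(C)C)cc(OCc4ccccc4)c(OC)c3[O+]2Cc2ccccc2)cc(OCc2ccccc2)c1OC.[Cl-] | intermediate (not isolated)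
12 | 7-(benzyloxy)-2-[3-(benzyloxy)-4,5-dimethoxyphenyl]-3-iodo-8-methoxy-4-oxo-4H-chromen-5-yl 2,2-dimethylpropanoate | COc1cc(-c2oc3c(OC)c(OCc4ccccc4)cc(OC(=O)C(C)(C)C)c3c(=O)c2I)cc(OCc2ccccc2)c1OC | intermediate
13 | {7-(benzyloxy)-2-[3-(benzyloxy)-4,5-dimethoxyphenyl]-8-methoxy-4-oxo-5-(pivaloyloxy)-4H-chromen-3-yl}magnesium chloride | COc1cc(-c2oc3c(OC)c(OCc4ccccc4)cc(OC(=O)C(C)(C)C)c3c(=O)c2[Mg]Cl)cc(OCc2ccccc2)c1OC | intermediate (not isolated)
14 | dimethyl {7-(benzyloxy)-2-[3-(benzyloxy)-4,5-dimethoxyphenyl]-8-methoxy-4-oxo-5-(pivaloyloxy)-4H-chromen-3-yl}boronate | COc1cc(-c2oc3c(OC)c(OCc4ccccc4)cc(OC(=O)C(C)(C)C)c3c(=O)c2B(OC)OC)cc(OCc2ccccc2)c1OC | intermediate (not isolated)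
15 | 7-(benzyloxy)-2-[3-(benzyloxy)-4,5-dimethoxyphenyl]-3-hydroxy-8-methoxy-4-oxo-4H-chromen-5-yl 2,2-dimethylpropanoate | COc1cc(-c2oc3c(OC)c(OCc4ccccc4)cc(OC(=O)C(C)(C)C)c3c(=O)c2O)cc(OCc2ccccc2)c1OC | intermediate
16 | 7-(benzyloxy)-2-[3-(benzyloxy)-4,5-dimethoxyphenyl]-3,5-dihydroxy-8-methoxy-4H-chromen-4-one | COc1cc(-c2oc3c(OC)c(OCc4ccccc4)cc(O)c3c(=O)c2O)cc(OCc2ccccc2)c1OC | intermediate (not isolated)
17 | 3,5,7-trihydroxy-2-(3-hydroxy-4,5-dimethoxyphenyl)-8-methoxy-4H-chromen-4-one | COc1cc(-c2oc3c(OC)c(O)cc(O)c3c(=O)c2O)cc(O)c1OC | target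

Total step count: 10. Longest linear sequence: 8 steps (steps 1, 2, 3, 4, 7, 8, 9, 10).

Steps most likely to fail

Step 8. Electrophilic iodination of the electron-rich arenes, or plain addition of ICl across the triple bond, may outrun ring closure. Fallback, setting out from 10 and returning at 15: chelation-controlled cleavage of the benzyl ether ortho to the ketone (BCl3, CH2Cl2, −78 °C) should give the o-hydroxyaryl ynone F1, whose only free hydroxyl is again the one next to the methoxy group. DMAP-catalysed 6-endo oxa-Michael cyclization (DMF, rt) should then give the 3-unsubstituted flavone F2. Epoxidation with dimethyldioxirane (acetone/CH2Cl2, 0 °C) should give the racemic 2,3-epoxide F3, which cat. p-TsOH isomerises to flavonol pivalate 15.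

Step 9. The C3 magnesium species may ring-open by β-elimination of the C8a phenoxide (the reverse of the cyclization), or the Grignard reagent may add to C4 or the pivalate. Fallback, setting out from 12 and returning at 15, with no carbanion at C3: Miyaura borylation (B2pin2, PdCl2(dppf), KOAc, dioxane, 80 °C) should give the pinacol boronate F7, and oxidation with NaBO3·4H2O in THF/H2O then gives 15.

Step 7. Oxidative addition at the di-ortho-substituted, electron-rich C–I bond may be slow, and CO-free Sonogashira coupling or oxidative dimerisation of 9 may compete. Fallback, setting out from 4 and returning at 10: magnesium-mediated ortho-formylation (MgCl2, Et3N, paraformaldehyde, MeCN, reflux) should give the salicylaldehyde F4, and pivaloylation (PivCl, Et3N, DMAP) the aldehyde pivalate F5. Addition of the lithium acetylide of 9 (n-BuLi, THF, −78 °C, cold AcOH quench to prevent acyl migration) should give the racemic propargylic alcohol F6, and MnO2 (CH2Cl2, rt) oxidises it to 10.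

Further compounds
F1 | step 8 | 5-(benzyloxy)-2-{3-[3-(benzyloxy)-4,5-dimethoxyphenyl]prop-2-ynoyl}-3-hydroxy-4-methoxyphenyl 2,2-dimethylpropanoate | COc1c(OCc2ccccc2)cc(OC(=O)C(C)(C)C)c(C(=O)C#Cc2cc(OC)c(OC)c(OCc3ccccc3)c2)c1O
F2 | step 8 | 7-(benzyloxy)-2-[3-(benzyloxy)-4,5-dimethoxyphenyl]-8-methoxy-4-oxo-4H-chromen-5-yl 2,2-dimethylpropanoate | COc1cc(-c2cc(=O)c3c(OC(=O)C(C)(C)C)cc(OCc4ccccc4)c(OC)c3o2)cc(OCc2ccccc2)c1OC
F3 | step 8 | racemic 2,3-epoxide of F2 (2,3-epoxy-2,3-dihydroflavone, cis-fused oxirane) | COc1cc(C23OC2C(=O)c4c(OC(=O)C(C)(C)C)cc(OCc5ccccc5)c(OC)c4O3)cc(OCc2ccccc2)c1OC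
F4 | step 7 | 2,4-bis(benzyloxy)-6-hydroxy-3-methoxybenzaldehyde | COc1c(OCc2ccccc2)cc(O)c(C=O)c1OCc1ccccc1
F5 | step 7 | 3,5-bis(benzyloxy)-2-formyl-4-methoxyphenyl 2,2-dimethylpropanoate | COc1c(OCc2ccccc2)cc(OC(=O)C(C)(C)C)c(C=O)c1OCc1ccccc1
F6 | step 7 | racemic 3,5-bis(benzyloxy)-2-{3-[3-(benzyloxy)-4,5-dimethoxyphenyl]-1-hydroxyprop-2-yn-1-yl}-4-methoxyphenyl 2,2-dimethylpropanoate | COc1c(OCc2ccccc2)cc(OC(=O)C(C)(C)C)c(C(O)C#Cc2cc(OC)c(OC)c(OCc3ccccc3)c2)c1OCc1ccccc1
F7 | step 9 | 7-(benzyloxy)-2-[3-(benzyloxy)-4,5-dimethoxyphenyl]-8-methoxy-4-oxo-3-(4,4,5,5-tetramethyl-1,3,2-dioxaborolan-2-yl)-4H-chromen-5-yl 2,2-dimethylpropanoate | COc1cc(-c2oc3c(OC)c(OCc4ccccc4)cc(OC(=O)C(C)(C)C)c3c(=O)c2B5OC(C)(C)C(C)(C)O5)cc(OCc2ccccc2)c1OC
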